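**Retrosynthetic overview**
- The last bond made is the aryl C7–OH bond of the chromene: a ketone-directed C–H hydroxylation of the 5-methoxy chromenyl benzyl ketone, whose only free ortho position is C7.
- The 5-OMe group comes from O-methylation of the ketone-chelated 5-hydroxy chromene.
- The pyran ring is the only ring built. It comes from a 2,4-dihydroxydeoxybenzoin and prenal by C–C condensation, then C–O ring closure (oxa-6π) onto the non-chelated hydroxyl.
- The deoxybenzoin comes from Friedel–Crafts acylation of resorcinol with 4-methoxyphenylacetic acid; both benzene rings are bought.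

Assumption: the target has no stereocentre and no stereogenic double bond (the ring alkene is held cis by the ring), so it is achiral and the "single enantiomer" is this one structure.

**Step 1**
Reactants: 1 resorcinol; 2 4-methoxyphenylacetic acid
Product: 3 1-(2,4-dihydroxyphenyl)-2-(4-methoxyphenyl)ethan-1-one
Conditions: BF3·Et2O (as solvent), 85 °C, 2 h; then aq NaOAc
Reagents that add atoms: none
Why: BF3-promoted Friedel–Crafts (Nencki-type) acylation goes at C4 of resorcinol (para to one OH, ortho to the other), and the chelated product resists a second acylation; no stereocentre is formed.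

**Step 2**
Reactants: 3 1-(2,4-dihydroxyphenyl)-2-(4-methoxyphenyl)ethan-1-one; 4 3-methylbut-2-enal (prenal)
Product: 6 1-(5-hydroxy-2,2-dimethyl-2H-chromen-6-yl)-2-(4-methoxyphenyl)ethan-1-one, via ortho-quinone methide 5 (not isolated)
Conditions: pyridine, 120 °C, sealed tube, 18 h
Reagents that add atoms: none
Why: Formal [3+3] chromene annulation: aldol-type attack of the carbon between the two hydroxyls on prenal and loss of water give ortho-quinone methide 5, whose oxa-6π electrocyclisation forms the O–C(CH3)2 bond on the free para-hydroxyl while the other hydroxyl stays chelated to the ketone (the outcome known for 2,4-dihydroxyacetophenone); no stereocentre is formed.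

**Step 3**
Reactants: 6 1-(5-hydroxy-2,2-dimethyl-2H-chromen-6-yl)-2-(4-methoxyphenyl)ethan-1-one
Product: 7 1-(5-methoxy-2,2-dimethyl-2H-chromen-6-yl)-2-(4-methoxyphenyl)ethan-1-one
Conditions: MeI (1.5 equiv), K2CO3 (2 equiv), acetone, reflux, 12 h
Reagents that add atoms: iodomethane, CI
Why: Williamson ether synthesis on the only phenol, which is far more acidic than the benzylic ketone C–H, so the carbonate-generated phenoxide is O-methylated; no stereocentre is formed.

**Step 4**
Reactants: 7 1-(5-methoxy-2,2-dimethyl-2H-chromen-6-yl)-2-(4-methoxyphenyl)ethan-1-one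
Product: 9 1-(7-hydroxy-5-methoxy-2,2-dimethyl-2H-chromen-6-yl)-2-(4-methoxyphenyl)ethan-1-one, via aryl pinacol boronate 8 (not isolated)
Conditions: [Ir(OMe)(cod)]2 (2.5 mol%), AsPh3 (10 mol%), B2pin2 (1.1 equiv), octane, 110 °C, 16 h; then NaBO3·4H2O (3 equiv), THF/H2O, rt, 2 h
Reagents that add atoms: bis(pinacolato)diboron, CC1(C)OB(OC1(C)C)B1OC(C)(C)C(C)(C)O1 (boron and pinacolate atoms of intermediate 8 only); sodium perborate tetrahydrate, [Na+].[Na+].O[B-]1(O)OO[B-](O)(O)OO1 (water of crystallisation not shown; gives the hydroxyl oxygen of 9)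
Why: Proposed new method: a one-pot, non-acidic ketone-directed C–H hydroxylation in which the 14-electron trivalent iridium tris(boryl) complex formed from [Ir(OMe)(cod)]2, B2pin2 and weakly bound AsPh3 binds the ketone oxygen of 7 and cleaves the only ortho C–H (C7–H; the other ortho position carries OMe) through a five-membered iridacycle, C–B reductive elimination gives boronate 8, and perborate turns C–B into C–O by 1,2-aryl shift from boron to oxygen without touching the chromene alkene; the closest known reactions are the iridium-catalysed ortho C–H borylation of simple aryl ketones and the one-pot arene borylation/oxidation to phenols, neither shown for an enolisable benzyl ketone on a 2H-chromene; no stereocentre is formed.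

**Compound list**
1 | resorcinol (benzene-1,3-diol) | Oc1cccc(O)c1 | starting material
2 | 4-methoxyphenylacetic acid | COc1ccc(CC(=O)O)cc1 | starting material
3 | 1-(2,4-dihydroxyphenyl)-2-(4-methoxyphenyl)ethan-1-one | COc1ccc(CC(=O)c2ccc(O)cc2O)cc1 | intermediate
4 | 3-methylbut-2-enal (prenal) | CC(C)=CC=O | starting material
5 | 5-hydroxy-4-[(4-methoxyphenyl)acetyl]-6-(3-methylbut-2-en-1-ylidene)cyclohexa-2,4-dien-1-one (ortho-quinone methide, not isolated, exocyclic alkene geometry not defined) | COc1ccc(CC(=O)C2=C(O)C(=CC=C(C)C)C(=O)C=C2)cc1 | intermediate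
6 | 1-(5-hydroxy-2,2-dimethyl-2H-chromen-6-yl)-2-(4-methoxyphenyl)ethan-1-one | COc1ccc(CC(=O)c2ccc3OC(C)(C)C=Cc3c2O)cc1 | intermediate
7 | 1-(5-methoxy-2,2-dimethyl-2H-chromen-6-yl)-2-(4-methoxyphenyl)ethan-1-one | COc1ccc(CC(=O)c2ccc3OC(C)(C)C=Cc3c2OC)cc1 | intermediate
8 | 1-[5-methoxy-2,2-dimethyl-7-(4,4,5,5-tetramethyl-1,3,2-dioxaborolan-2-yl)-2H-chromen-6-yl]-2-(4-methoxyphenyl)ethan-1-one (aryl pinacol boronate, not isolated) | COc1ccc(CC(=O)c2c(B3OC(C)(C)C(C)(C)O3)cc4OC(C)(C)C=Cc4c2OC)cc1 | intermediate
9 | 1-(7-hydroxy-5-methoxy-2,2-dimethyl-2H-chromen-6-yl)-2-(4-methoxyphenyl)ethan-1-one | COc1ccc(CC(=O)c2c(O)cc3c(c2OC)C=CC(C)(C)O3)cc1 | target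

**Totals**
Total step count: 4. Longest linear sequence: 4 (1 → 3 → 6 → 7 → 9).

**Three steps most likely to fail**

Step 4 (the proposed new step). The risks are:
- hydroboration or reduction of the chromene alkene by the HBpin that is released;
- weak direction by a ketone twisted by the neighbouring OMe, giving undirected borylation at C8 or on the anisyl ring;
- Dakin-type cleavage of the electron-rich ortho-hydroxy ketone if the oxidation is pushed.

The fallback uses only known reactions and carries the 7-oxygen in from the start. It sets out from 2 and comes back at 9.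
- Purchased phloroglucinol (Oc1cc(O)cc(O)c1) is acylated with 2 in BF3·Et2O at 80 °C to give 1-(2,4,6-trihydroxyphenyl)-2-(4-methoxyphenyl)ethan-1-one F1.
- The most acidic, non-chelated para-hydroxyl is O-propargylated with 3-chloro-3-methylbut-1-yne (CC(C)(Cl)C#C; CuCl2·2H2O cat., DBU, MeCN, 0 °C) to give 1-[2,6-dihydroxy-4-(2-methylbut-3-yn-2-yloxy)phenyl]-2-(4-methoxyphenyl)ethan-1-one F2.
- One of the two equivalent ortho-hydroxyls is protected (MOMCl, COCCl; iPr2NEt, CH2Cl2, 0 °C), the other staying chelated, to give 1-[2-hydroxy-6-(methoxymethoxy)-4-(2-methylbut-3-yn-2-yloxy)phenyl]-2-(4-methoxyphenyl)ethan-1-one F3.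
- Heating in xylene at 140 °C brings about the aryl propargyl Claisen rearrangement, 1,5-hydrogen shift and oxa-6π closure. Chelation-induced bond fixation sends it to the carbon next to the free chelated hydroxyl, giving 1-[5-hydroxy-7-(methoxymethoxy)-2,2-dimethyl-2H-chromen-6-yl]-2-(4-methoxyphenyl)ethan-1-one F4.
- MeI/K2CO3 in acetone gives 1-[5-methoxy-7-(methoxymethoxy)-2,2-dimethyl-2H-chromen-6-yl]-2-(4-methoxyphenyl)ethan-1-one F5.
- HCl in MeOH at 40 °C removes the acetal and gives 9.

Step 2. The risks are a modest yield, condensation of prenal with the deoxybenzoin methylene and chelated hydroxyl (isoflavanone-type by-products), and some ring closure onto the chelated hydroxyl.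

The fallback replaces the condensation by O-alkylation and a sigmatropic cascade. It sets out from 3 and comes back at 6.
- The non-chelated 4-hydroxyl of 3 is alkylated with 3-chloro-3-methylbut-1-yne (CuCl2·2H2O cat., DBU, MeCN, 0 °C) to give 1-[2-hydroxy-4-(2-methylbut-3-yn-2-yloxy)phenyl]-2-(4-methoxyphenyl)ethan-1-one F6.
- Heating F6 in N,N-diethylaniline at 180 °C gives 6 by Claisen rearrangement to the carbon between the two oxygens, 1,5-hydrogen shift and oxa-6π closure.

Step 3. The risks are slow alkylation of the strongly chelated, doubly flanked phenol and, if forced, C-methylation of the benzylic methylene through the enolate.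

The fallback avoids base and enolate altogether. It sets out from 6 and comes back at 7. It is a Mitsunobu etherification (MeOH, PPh3, DIAD, THF, 0 °C to rt), in which methanol is activated as an alkoxyphosphonium electrophile under neutral conditions and the phenol is the acid partner. It makes no new compound: none F0.

**Further compounds**
F1 | step 4 | 1-(2,4,6-trihydroxyphenyl)-2-(4-methoxyphenyl)ethan-1-one | COc1ccc(CC(=O)c2c(O)cc(O)cc2O)cc1
F2 | step 4 | 1-[2,6-dihydroxy-4-(2-methylbut-3-yn-2-yloxy)phenyl]-2-(4-methoxyphenyl)ethan-1-one | COc1ccc(CC(=O)c2c(O)cc(OC(C)(C)C#C)cc2O)cc1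
F3 | step 4 | 1-[2-hydroxy-6-(methoxymethoxy)-4-(2-methylbut-3-yn-2-yloxy)phenyl]-2-(4-methoxyphenyl)ethan-1-one | COCOc1cc(OC(C)(C)C#C)cc(O)c1C(=O)Cc1ccc(OC)cc1
F4 | step 4 | 1-[5-hydroxy-7-(methoxymethoxy)-2,2-dimethyl-2H-chromen-6-yl]-2-(4-methoxyphenyl)ethan-1-one | COCOc1cc2OC(C)(C)C=Cc2c(O)c1C(=O)Cc1ccc(OC)cc1
F5 | step 4 | 1-[5-methoxy-7-(methoxymethoxy)-2,2-dimethyl-2H-chromen-6-yl]-2-(4-methoxyphenyl)ethan-1-one | COCOc1cc2OC(C)(C)C=Cc2c(OC)c1C(=O)Cc1ccc(OC)cc1
F6 | step 2 | 1-[2-hydroxy-4-(2-methylbut-3-yn-2-yloxy)phenyl]-2-(4-methoxyphenyl)ethan-1-one | COc1ccc(CC(=O)c2ccc(OC(C)(C)C#C)cc2O)cc1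
F0 | step 3 | none | none
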